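**Plan**

1. Retrosynthesis: the cyclopentane CH2 is traced back to a CH–OTBS helper. One pericyclic cascade then cuts four ring bonds: the two Diels–Alder bonds of the ester-bearing cyclohexene/cyclopentane, the cyclobutane ring-fusion bond (6π), and the cyclobutane bond between the decenyl-bearing CH and the CH attached to the cyclopentane carbon (8π). The resulting linear C24 heptaenoate is cut at its central (Z)-alkene (from an alkyne, C(sp)–C(sp2)) into dienyne 9 and iodotrienoate 18.
2. Enabling feature: the trans-1,2-disubstituted cyclobutane is cis-fused to a cyclohexene. These eight carbons are a folded (E,Z,Z,E)-octatetraene whose termini are the two substituted cyclobutane CH groups. The cyclopentane and the ester-bearing cyclohexene are the imprint of an (E,E)-dienoate, one carbon from a terminus, added across the cyclohexadiene.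
3. Forward order: alkyl fragment 9 (steps 1–5) and ester fragment 18 (steps 6–10) are joined by Sonogashira coupling (step 11). A cis semi-reduction then releases the tetraene, which closes to the eight-membered ring, then the four/six-membered pair, then the five/six-membered pair (step 12). The helper oxygen is removed in steps 13–15.
4. Stereochemistry: one carbinol centre is set by catalysis (step 7). It steers the sense of the 8π closure, and all eight ring stereocentres follow by orbital symmetry and the tether; the carbinol centre is then erased. Alkene geometries come from stereoretentive Suzuki coupling (E), Wittig (E), Peterson (Z), hydrozirconation (E) and zinc semi-reduction (Z).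

Key step: step 12

Remark: the sense of torquoinduction is assigned from an inside-alkoxy model of the allylic silyl ether. If it proves opposite, only the ligand antipode in step 7 changes (6S series); the route is otherwise identical.

**Route**

Step 1
Reactants: 1 oct-7-en-1-ol; 2 (E)-1-bromoprop-1-ene
Product: 3 (E)-undec-9-en-1-ol
Conditions: 9-BBN (2.2 equiv), THF, 0 °C to rt; then 2, PdCl2(dppf) (cat.), 3 M aq NaOH, THF, 60 °C
Reagents that add atoms: none
Why: B-alkyl Suzuki–Miyaura coupling, in which anti-Markovnikov hydroboration gives the primary alkylborane and the coupling retains the (E) geometry of the bromide (the free hydroxyl only consumes a second equivalent of borane).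

Step 2
Reactants: 3 (E)-undec-9-en-1-ol
Product: 4 (E)-undec-9-enal
Conditions: PhI(OAc)2, TEMPO (cat.), CH2Cl2, rt
Reagents that add atoms: none
Why: Oxoammonium (TEMPO) oxidation stops at the aldehyde and leaves the isolated alkene untouched.

Step 3
Reactants: 4 (E)-undec-9-enal; 5 (triphenylphosphoranylidene)acetaldehyde
Product: 6 (2E,11E)-trideca-2,11-dienal
Conditions: toluene, 80 °C
Reagents that add atoms: none
Why: Wittig olefination with a formyl-stabilised ylide should give the (E)-enal, as is usual for stabilised ylides.

Step 4
Reactants: 6 (2E,11E)-trideca-2,11-dienal; 7 1,3-bis(triisopropylsilyl)propyne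
Product: 8 triisopropyl[(3Z,5E,14E)-hexadeca-3,5,14-trien-1-yn-1-yl]silane
Conditions: 7, n-BuLi, THF, −20 °C; then 6, −78 °C to rt
Reagents that add atoms: none
Why: Peterson olefination of the lithiated bis-silylpropyne (Corey–Rücker Z-enyne synthesis), in which the bulky silyl groups favour the adduct that syn-eliminates to the (Z)-enyne and the hard organolithium adds 1,2 to the enal.

Step 5
Reactants: 8 triisopropyl[(3Z,5E,14E)-hexadeca-3,5,14-trien-1-yn-1-yl]silane
Product: 9 (3Z,5E,14E)-hexadeca-3,5,14-trien-1-yne
Conditions: TBAF, THF, 0 °C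
Reagents that add atoms: none
Why: Fluoride cleaves the C(sp)–Si bond, and no other fluoride- or base-sensitive group is present.

Step 6
Reactants: 10 (E)-4,4-dimethoxybut-2-enal; 11 methyl (triphenylphosphoranylidene)acetate
Product: 13 methyl (2E,4E)-6-oxohexa-2,4-dienoate, via dimethyl acetal 12 (not isolated)
Conditions: CH2Cl2, rt; then 1 M aq HCl, THF, rt
Reagents that add atoms: water, O
Why: Wittig olefination with the ester-stabilised ylide should give the new (E)-alkene while the acetal masks the second aldehyde, which dilute acid then releases in the same flask.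

Step 7
Reactants: 13 methyl (2E,4E)-6-oxohexa-2,4-dienoate; 14 ethynyltrimethylsilane
Product: 15 methyl (2E,4E,6R)-6-hydroxy-8-(trimethylsilyl)octa-2,4-dien-7-ynoate
Conditions: Me2Zn, ProPhenol ligand (antipode that gives the 6R alcohol, 20 mol %), Ph3P=O (40 mol %), toluene, 4 °C
Reagents that add atoms: none
Why: Zn–ProPhenol-catalysed enantioselective alkynylation of an enal, in which the dinuclear zinc catalyst binds aldehyde and alkynyl group and delivers the alkynyl to one carbonyl face, setting the only stereocentre made by catalysis.

Step 8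
Reactants: 15 methyl (2E,4E,6R)-6-hydroxy-8-(trimethylsilyl)octa-2,4-dien-7-ynoate
Product: 16 methyl (2E,4E,6R)-6-[(tert-butyldimethylsilyl)oxy]-8-(trimethylsilyl)octa-2,4-dien-7-ynoate
Conditions: TBSCl, imidazole, DMF, 0 °C to rt
Reagents that add atoms: tert-butyldimethylsilyl chloride (TBSCl), CC(C)(C)[Si](C)(C)Cl
Why: Standard silylation of a secondary alcohol, which protects the doubly activated carbinol and installs the allylic silyl ether that later steers the electrocyclization.

Step 9
Reactants: 16 methyl (2E,4E,6R)-6-[(tert-butyldimethylsilyl)oxy]-8-(trimethylsilyl)octa-2,4-dien-7-ynoate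
Product: 17 methyl (2E,4E,6R)-6-[(tert-butyldimethylsilyl)oxy]octa-2,4-dien-7-ynoate
Conditions: AgNO3 (0.2 equiv), acetone/H2O/CH2Cl2, rt, dark
Reagents that add atoms: none
Why: Silver-catalysed protodesilylation removes only the alkynyl SiMe3 group under neutral conditions, so the O–TBS bond survives and the acidic carbinol C–H (vinylogous to the ester) is not exposed to base.

Step 10
Reactants: 17 methyl (2E,4E,6R)-6-[(tert-butyldimethylsilyl)oxy]octa-2,4-dien-7-ynoate
Product: 18 methyl (2E,4E,6R,7E)-6-[(tert-butyldimethylsilyl)oxy]-8-iodoocta-2,4,7-trienoate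
Conditions: Cp2Zr(H)Cl (1.3 equiv), THF, rt, dark; then I2, 0 °C
Reagents that add atoms: iodine, II
Why: Hydrozirconation adds Zr–H syn with zirconium on the terminal carbon, and iodinolysis with retention gives the (E)-vinyl iodide; the terminal alkyne should react much faster than the ester or the diene.

Step 11
Reactants: 18 methyl (2E,4E,6R,7E)-6-[(tert-butyldimethylsilyl)oxy]-8-iodoocta-2,4,7-trienoate; 9 (3Z,5E,14E)-hexadeca-3,5,14-trien-1-yne
Product: 19 methyl (2E,4E,6R,7E,11Z,13E,22E)-6-[(tert-butyldimethylsilyl)oxy]tetracosa-2,4,7,11,13,22-hexaen-9-ynoate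
Conditions: Pd(PPh3)4 (5 mol %), CuI (10 mol %), Et3N, THF, rt, degassed, dark
Reagents that add atoms: none
Why: Sonogashira coupling at room temperature joins the two fragments with retention of every alkene geometry.

Step 12
Reactants: 19 methyl (2E,4E,6R,7E,11Z,13E,22E)-6-[(tert-butyldimethylsilyl)oxy]tetracosa-2,4,7,11,13,22-hexaen-9-ynoate
Product: 23 tetracyclic silyl ether (target skeleton with an OTBS group on the cyclopentane carbon next to the cyclobutane), via tetraene 20 (not isolated), via cyclooctatriene 21 (not isolated), via bicyclooctadiene 22 (not isolated)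
Conditions: Zn dust activated with Cu(OAc)2 and AgNO3, MeOH/H2O/1,4-dioxane, 25 °C, dark; filter, extract; then toluene, BHT (cat.), 110 °C; chromatography
Reagents that add atoms: none
Why: The zinc couple transfers two hydrogens cis to the only alkyne, and the (E,Z,Z,E)-tetraene 20 closes at room temperature by thermal conrotatory 8π electrocyclization between its two terminal carbons (the future cyclobutane CH–CH bond) to cyclooctatriene 21, whose triene closes by disrotatory 6π electrocyclization to the cis-fused bicyclo[4.2.0]octadiene 22, and at 110 °C the (E,E)-dienoate arm of 22 adds as the 4π partner across the nearer C=C of the cyclohexadiene. The closest known reaction type is the thermal 8π–6π electrocyclization cascade of (E,Z,Z,E)-tetraenes followed by intramolecular Diels–Alder reaction, including variants whose torquoselectivity is steered by a resident stereocentre next to a tetraene terminus. The eight-membered ring closes by 8π conrotation, it contracts transannularly to the four- and six-membered rings by 6π disrotation, and the cyclopentane and the ester-bearing cyclohexene close together by a suprafacial [4+2] addition on the ring face that carries the tether, exo to the cyclohexadiene as the one-carbon tether demands. The two (E)-termini and conrotation make the cyclobutane substituents trans; the sense of rotation is set by the silyloxy stereocentre, which is expected to react with its C–O bond inside, the dienyl group anti to the forming bond and the hydrogen outside (where a larger group would meet the first CH2 of the decenyl chain); disrotation makes the cyclobutane ring fusion cis, and the four Diels–Alder centres follow from the (E,E)-diene geometry and the tether. The step needs torquoselectivity, which rests on this substrate control, and it needs funnelling of the endo and exo isomers of 22, which interconvert by retro-6π opening while only the isomer with the dienoate arm endo can cyclise. It also needs the dienoate to act as diene and not as dienophile, which rests on the (E,E)-diene reaching the adjacent ring alkene in its s-cis form through the one-carbon tether; the minor diastereomer, which carries the antipodal ring system, is removed by chromatography here so that the enantiopurity of 15 passes into the target.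

Step 13
Reactants: 23 tetracyclic silyl ether
Product: 24 tetracyclic secondary alcohol (hydroxyl on the cyclopentane carbon next to the cyclobutane)
Conditions: HF·pyridine, THF/pyridine, 0 °C to rt
Reagents that add atoms: none
Why: Acidic fluoride cleaves the Si–O bond without base, so the epimerisable, deconjugated ester α-carbon is not disturbed.

Step 14
Reactants: 24 tetracyclic secondary alcohol
Product: 25 O-phenyl thionocarbonate of 24
Conditions: PhOC(S)Cl, pyridine, DMAP (cat.), CH2Cl2, 0 °C to rt
Reagents that add atoms: O-phenyl chlorothionoformate, S=C(Cl)Oc1ccccc1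
Why: DMAP-catalysed acylation of the secondary alcohol gives the Barton–McCombie precursor under conditions too weakly basic to move the β,γ-alkene into conjugation.

Step 15
Reactants: 25 O-phenyl thionocarbonate of 24
Product: 26 target CNP0133550.1
Conditions: Bu3SnH (excess, 0.5 M), Et3B (cat.), air (trace), toluene, rt
Reagents that add atoms: none
Why: Barton–McCombie deoxygenation, in which the stannyl radical adds to C=S and β-scission gives a ring-held secondary radical that should be reduced by concentrated tin hydride at room temperature faster than cyclobutylcarbinyl opening; no stereocentre remains at this carbon.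

**Compound list**

1 | oct-7-en-1-ol | C=CCCCCCCO | starting material
2 | (E)-1-bromoprop-1-ene | C/C=C/Br | starting material
3 | (E)-undec-9-en-1-ol | C/C=C/CCCCCCCCO | intermediate
4 | (E)-undec-9-enal | C/C=C/CCCCCCCC=O | intermediate
5 | (triphenylphosphoranylidene)acetaldehyde | O=CC=P(c1ccccc1)(c1ccccc1)c1ccccc1 | starting material
6 | (2E,11E)-trideca-2,11-dienal | C/C=C/CCCCCCC/C=C/C=O | intermediate
7 | 1,3-bis(triisopropylsilyl)propyne | CC(C)[Si](C(C)C)(C(C)C)CC#C[Si](C(C)C)(C(C)C)C(C)C | starting material
8 | triisopropyl[(3Z,5E,14E)-hexadeca-3,5,14-trien-1-yn-1-yl]silane | C/C=C/CCCCCCC/C=C/C=C\C#C[Si](C(C)C)(C(C)C)C(C)C | intermediate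
9 | (3Z,5E,14E)-hexadeca-3,5,14-trien-1-yne | C/C=C/CCCCCCC/C=C/C=C\C#C | intermediate
10 | (E)-4,4-dimethoxybut-2-enal | COC(OC)/C=C/C=O | starting material
11 | methyl (triphenylphosphoranylidene)acetate | COC(=O)C=P(c1ccccc1)(c1ccccc1)c1ccccc1 | starting material
12 | methyl (2E,4E)-6,6-dimethoxyhexa-2,4-dienoate | COC(OC)/C=C/C=C/C(=O)OC | intermediate
13 | methyl (2E,4E)-6-oxohexa-2,4-dienoate | COC(=O)/C=C/C=C/C=O | intermediate
14 | ethynyltrimethylsilane | C#C[Si](C)(C)C | starting material
15 | methyl (2E,4E,6R)-6-hydroxy-8-(trimethylsilyl)octa-2,4-dien-7-ynoate | COC(=O)/C=C/C=C/[C@@H](O)C#C[Si](C)(C)C | intermediate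
16 | methyl (2E,4E,6R)-6-[(tert-butyldimethylsilyl)oxy]-8-(trimethylsilyl)octa-2,4-dien-7-ynoate | COC(=O)/C=C/C=C/[C@@H](O[Si](C)(C)C(C)(C)C)C#C[Si](C)(C)C | intermediate
17 | methyl (2E,4E,6R)-6-[(tert-butyldimethylsilyl)oxy]octa-2,4-dien-7-ynoate | COC(=O)/C=C/C=C/[C@@H](O[Si](C)(C)C(C)(C)C)C#C | intermediate
18 | methyl (2E,4E,6R,7E)-6-[(tert-butyldimethylsilyl)oxy]-8-iodoocta-2,4,7-trienoate | COC(=O)/C=C/C=C/[C@@H](O[Si](C)(C)C(C)(C)C)/C=C/I | intermediate
19 | methyl (2E,4E,6R,7E,11Z,13E,22E)-6-[(tert-butyldimethylsilyl)oxy]tetracosa-2,4,7,11,13,22-hexaen-9-ynoate | C/C=C/CCCCCCC/C=C/C=C\C#C/C=C/[C@H](O[Si](C)(C)C(C)(C)C)/C=C/C=C/C(=O)OC | intermediate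
20 | methyl (2E,4E,6S,7E,9Z,11Z,13E,22E)-6-[(tert-butyldimethylsilyl)oxy]tetracosa-2,4,7,9,11,13,22-heptaenoate | C/C=C/CCCCCCC/C=C/C=C\C=C/C=C/[C@H](O[Si](C)(C)C(C)(C)C)/C=C/C=C/C(=O)OC | intermediate
21 | methyl (2E,4E)-6-[(tert-butyldimethylsilyl)oxy]-6-[trans-8-((E)-dec-8-en-1-yl)cycloocta-2,4,6-trien-1-yl]hexa-2,4-dienoate (absolute configuration as in the SMILES) | C/C=C/CCCCCCC[C@@H]1/C=C\C=C/C=C\[C@H]1[C@H](O[Si](C)(C)C(C)(C)C)/C=C/C=C/C(=O)OC | intermediate
22 | methyl (2E,4E)-6-[(tert-butyldimethylsilyl)oxy]-6-[8-((E)-dec-8-en-1-yl)bicyclo[4.2.0]octa-2,4-dien-7-yl]hexa-2,4-dienoate, cis-fused, dienoate arm endo, decenyl chain exo and trans to the arm (absolute configuration as in the SMILES) | C/C=C/CCCCCCC[C@@H]1[C@H]2C=CC=C[C@H]2[C@H]1[C@H](O[Si](C)(C)C(C)(C)C)/C=C/C=C/C(=O)OC | intermediate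
23 | tetracyclic silyl ether: the target with a tert-butyldimethylsilyloxy group on the cyclopentane carbon next to the cyclobutane, oxygen cis (on the five-membered ring) to the cyclobutane carbon that bears the decenyl chain | C/C=C/CCCCCCC[C@@H]1[C@H]2C=C[C@@H]3[C@@H]4[C@H]2[C@H]1[C@H](O[Si](C)(C)C(C)(C)C)[C@H]4C=C[C@H]3C(=O)OC | intermediate
24 | tetracyclic secondary alcohol: 23 with free hydroxyl | C/C=C/CCCCCCC[C@@H]1[C@H]2C=C[C@@H]3[C@@H]4[C@H]2[C@H]1[C@H](O)[C@H]4C=C[C@H]3C(=O)OC | intermediate
25 | O-phenyl thionocarbonate of 24 | C/C=C/CCCCCCC[C@@H]1[C@H]2C=C[C@@H]3[C@@H]4[C@H]2[C@H]1[C@H](OC(=S)Oc5ccccc5)[C@H]4C=C[C@H]3C(=O)OC | intermediate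
26 | CNP0133550.1: methyl ester of the cyclobutane/cyclohexene/cyclopentane/cyclohexene tetracycle with the (E)-dec-8-enyl chain on the cyclobutane | C/C=C/CCCCCCC[C@@H]1[C@H]2C=C[C@@H]3[C@@H]4[C@H]2[C@H]1C[C@H]4C=C[C@H]3C(=O)OC | target

**Totals and risks**

Total step count: 15. Longest linear sequence: 10 steps (steps 1–5 or 6–10, then 11–15).

Step 12. Low torquoselectivity would cost material but not purity, because the diastereomers are separable and each is enantiopure. The process that could stop the route is a wrong periselectivity of the last [4+2]: the electron-poor γ,δ-alkene of the dienoate could act as the 2π partner toward the cyclohexadiene and give a bicyclo[2.2.2]octene. The fallback sets out from 19 and comes back at 23. Compound 19 is semi-reduced as in step 12 but kept at room temperature, so the electrocyclizations stop at bicyclooctadiene 22. The ester is reduced with i-Bu2AlH (CH2Cl2, −78 °C) to the bicyclic dienol F1. Heating in toluene (110 °C) then lets the unactivated diene serve only as the 4π partner and should give the tetracyclic primary alcohol F2. TEMPO (cat.)/NaOCl (cat.)/NaClO2 in buffered MeCN oxidises it to the tetracyclic carboxylic acid F3, and TMSCHN2 (MeOH/toluene) returns 23.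

Step 15. The secondary radical is cyclobutylcarbinyl and homoallylic, so cyclobutane opening or a 1,2-vinyl shift may compete with hydrogen transfer from tin. The fallback sets out from 24 and comes back at 26. Dess–Martin periodinane (NaHCO3, CH2Cl2) oxidises 24 to the tetracyclic cyclopentanone F4. TsNHNH2 (EtOH, rt) gives the tosylhydrazone F5. Catecholborane (CHCl3, 0 °C) followed by NaOAc·3H2O (reflux), a Kabalka-type hydrazone reduction, turns C=N into CH2 through a diazene and needs no chain-carrying radical that must find a tin hydride; it gives 26.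

Step 7. Background addition of the alkynylzinc to the electron-poor dienal could lower the enantiofacial selectivity, and any shortfall would pass unchanged into the target. The fallback sets out from 13 and comes back at 15. Lithium (trimethylsilyl)acetylide (from 14 and n-BuLi, THF, −78 °C) adds to 13 to give the racemic carbinol F6. MnO2 (CH2Cl2) oxidises it to the ynone F7. Noyori asymmetric transfer hydrogenation with RuCl(p-cymene)(TsDPEN) (antipode for the 6R alcohol, i-PrOH) returns 15.

**Further compounds**

F1 | step 12 | bicyclic dienol: 22 with the ester reduced to CH2OH | C/C=C/CCCCCCC[C@@H]1[C@H]2C=CC=C[C@H]2[C@H]1[C@H](O[Si](C)(C)C(C)(C)C)/C=C/C=C/CO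
F2 | step 12 | tetracyclic primary alcohol: 23 with CH2OH in place of CO2Me | C/C=C/CCCCCCC[C@@H]1[C@H]2C=C[C@@H]3[C@@H]4[C@H]2[C@H]1[C@H](O[Si](C)(C)C(C)(C)C)[C@H]4C=C[C@H]3CO
F3 | step 12 | tetracyclic carboxylic acid: 23 with CO2H in place of CO2Me | C/C=C/CCCCCCC[C@@H]1[C@H]2C=C[C@@H]3[C@@H]4[C@H]2[C@H]1[C@H](O[Si](C)(C)C(C)(C)C)[C@H]4C=C[C@H]3C(=O)O
F4 | step 15 | tetracyclic cyclopentanone: 24 oxidised at the carbinol carbon | C/C=C/CCCCCCC[C@@H]1[C@H]2C=C[C@@H]3[C@@H]4[C@H]2[C@H]1C(=O)[C@H]4C=C[C@H]3C(=O)OC
F5 | step 15 | tosylhydrazone of F4 | C/C=C/CCCCCCC[C@@H]1[C@H]2C=C[C@@H]3[C@@H]4[C@H]2[C@H]1C(=NNS(=O)(=O)c5ccc(C)cc5)[C@H]4C=C[C@H]3C(=O)OC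
F6 | step 7 | racemic methyl (2E,4E)-6-hydroxy-8-(trimethylsilyl)octa-2,4-dien-7-ynoate | COC(=O)/C=C/C=C/C(O)C#C[Si](C)(C)C
F7 | step 7 | methyl (2E,4E)-6-oxo-8-(trimethylsilyl)octa-2,4-dien-7-ynoate | COC(=O)/C=C/C=C/C(=O)C#C[Si](C)(C)C
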